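**Retrosynthetic overview**
- The cyclobutane C6–C7–C3a'–C7a' joins two identical C12 skeletons. The target is the cross [2+2] dimer of (Z)-ligustilide 11: the C6=C7 alkene in the carbocycle (ring A) of one molecule has added across the C3a'=C7a' ring-fusion alkene of the other, and this hidden dimer symmetry makes the key step possible.
- Key disconnection: both cyclobutane bonds, C6–C7a' and the ring-closing C7–C3a', in one enantioselective [2+2] photocycloaddition inside an energy-transfer photoenzyme ([2+2] photocyclase class), which sets all four stereocentres.
- (Z)-Ligustilide 11: butenolide ring by silver-catalysed 5-exo-dig lactonization of a cis-enynoic acid; alkyne by Sonogashira coupling of a dienyl triflate; oxygenated cyclohexadiene by Birch reduction of methyl 2-methoxybenzoate.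
- Ring order: carbocycle (from the arene, steps 1–3), butenolide (step 6), cyclobutane (step 7).

Key step: step 7

Remark: atom labels are those of ligustilide (C1 lactone carbonyl, O2, C3, C3a, C4–C7, C7a, C8 the first butylidene carbon), primed for the half whose C3a'/C7a' are quaternary in the target; the photoenzyme variant of step 7 is assumed to be obtained beforehand by directed evolution of an energy-transfer photoenzyme scaffold screened on 11.

**Step 1**
Reactants: 1 methyl 2-methoxybenzoate
Product: 3 methyl 2-methoxycyclohexa-2,5-diene-1-carboxylate (racemic), via potassium dienolate 2 (not isolated)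
Conditions: K (2.3 equiv), t-BuOH (1.0 equiv), NH3/THF, −78 °C; then solid NH4Cl, −78 °C → rt
Reagents that add atoms: none
Why: Birch reduction of an ortho-alkoxybenzoate, in which two-electron reduction and protonation at C4 by tert-butanol give the ester dienolate and kinetic protonation at C1 by NH4Cl should give the skipped-diene ester as a racemate whose stereocentre is erased in step 3.

**Step 2**
Reactants: 3 methyl 2-methoxycyclohexa-2,5-diene-1-carboxylate
Product: 4 methyl 6-oxocyclohex-2-ene-1-carboxylate (racemic; in equilibrium with its dienol methyl 2-hydroxycyclohexa-1,5-diene-1-carboxylate)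
Conditions: 1 M HCl, THF, 0 °C, argon; used crude
Reagents that add atoms: water, O
Why: acid-catalysed enol ether hydrolysis (C-protonation, then collapse of the hemiketal) should unmask the ketone under conditions mild enough to leave the isolated alkene and the ester untouched, giving an easily enolised β-keto ester that is carried on at once.

**Step 3**
Reactants: 4 methyl 6-oxocyclohex-2-ene-1-carboxylate
Product: 6 methyl 2-{[(trifluoromethyl)sulfonyl]oxy}cyclohexa-1,5-diene-1-carboxylate, via sodium dienolate 5 (not isolated)
Conditions: NaH, Et2O, 0 °C; then Tf2O, −78 → 0 °C
Reagents that add atoms: trifluoromethanesulfonic anhydride, O=S(=O)(OS(=O)(=O)C(F)(F)F)C(F)(F)F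
Why: enol triflate formation by O-sulfonylation of a β-keto ester enolate, in which removal of the doubly activated allylic C1–H gives one cross-conjugated dienolate (the same from either keto tautomer) that the hard electrophile should capture at the ketone oxygen, fixing the C1=C2/C5=C6 diene.

**Step 4**
Reactants: 6 methyl 2-{[(trifluoromethyl)sulfonyl]oxy}cyclohexa-1,5-diene-1-carboxylate; 7 pent-1-yne
Product: 8 methyl 2-(pent-1-yn-1-yl)cyclohexa-1,5-diene-1-carboxylate
Conditions: PdCl2(PPh3)2 (3 mol %), CuI (6 mol %), Et3N (2 equiv), THF, rt, argon
Reagents that add atoms: none
Why: Sonogashira coupling, for which β-triflyloxy enoates are among the most reactive vinyl electrophiles toward zerovalent palladium, so the copper acetylide of the unhindered alkyne should couple at room temperature without disturbing the diene.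

**Step 5**
Reactants: 8 methyl 2-(pent-1-yn-1-yl)cyclohexa-1,5-diene-1-carboxylate
Product: 10 2-(pent-1-yn-1-yl)cyclohexa-1,5-diene-1-carboxylic acid, via lithium carboxylate 9 (not isolated)
Conditions: LiOH·H2O (3 equiv), THF/MeOH/H2O, 0 °C → rt, argon, dark; then 1 M HCl to pH 3, 0 °C
Reagents that add atoms: lithium hydroxide, [Li+].[OH-]
Why: ester saponification under cold, oxygen-free conditions should give the acid without moving the ring double bonds, the cis arrangement of carboxylate and alkyne needed for step 6 being fixed by the ring.

**Step 6**
Reactants: 10 2-(pent-1-yn-1-yl)cyclohexa-1,5-diene-1-carboxylic acid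
Product: 11 (Z)-ligustilide [(3Z)-3-butylidene-4,5-dihydro-2-benzofuran-1(3H)-one]
Conditions: Ag2CO3 (5 mol %), DMF, rt, dark, argon
Reagents that add atoms: none
Why: silver-catalysed 5-exo-dig cycloisomerization (the mode established for (Z)-2-en-4-ynoic acids with Ag2CO3), in which anti attack of the carboxylate on the silver-activated alkyne and protodemetalation with retention should place oxygen and propyl cis on the new exocyclic alkene, i.e. the Z-butylidene group, with no atoms gained or lost.

**Step 7**
Reactants: 11 (Z)-ligustilide (two molecules)
Product: 12 (6S,7R,3a'R,7a'S)-6.7a',7.3a'-cyclodimer of (Z)-ligustilide (target)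
Conditions: engineered energy-transfer photoenzyme ([2+2] photocyclase with a genetically encoded thioxanthone sensitizer, 1 mol %), potassium phosphate buffer pH 7.0/MeCN 9:1, 405 nm LED, 4 °C, argon
Reagents that add atoms: none
Why: Proposed new method: two molecules of 11 are bound stacked in the hydrophobic pocket so that C6 lies over C7a' and C7 over C3a'; the thioxanthone side chain absorbs at 405 nm, where 11 should be transparent, and passes its triplet energy to the enoate of the molecule that becomes the primed unit, whose C7a' bonds to C6 of the ground-state partner to give a triplet 1,4-biradical (pentadienyl-type radical at C7, allyl radical at C3a') that after intersystem crossing collapses through the C7–C3a' bond. The closest known reaction types are the enantioselective intra- and bimolecular [2+2] photocycloadditions catalysed by engineered energy-transfer photoenzymes carrying benzophenone or thioxanthone sensitizers, and the sensitized [2+2] photodimerization of cyclic enoates and 2(5H)-furanones. One ring is closed, the cyclobutane C6–C7–C3a'–C7a', in a stepwise intermolecular [2π+2π] mode whose ring-closing event is the 1,4-biradical recombination C7–C3a'. The cis relation of H6 and H7 and the cis fusion at C3a'/C7a' are enforced by the rings that carry these atoms; the placement of ring A on the same face as the flat lactone of the primed unit and opposite to its puckered cyclohexene follows the less hindered stacking; and the absolute sense, i.e. which enantiotopic face of C3a'=C7a' is covered, is set by the chiral pocket alone. The step needs chemoselectivity (C6=C7 of one partner with C3a'=C7a' of the other, not C3=C8 and not a [4+2] mode), the stated regiochemistry, retention of both Z-butylidene groups and enantioselectivity; the substrate contributes its only unhindered disubstituted alkene C6=C7 and the fact that both radical centres of the biradical are allylic, while regio- and enantiocontrol must come from the evolved pocket, which should also exclude oxygen and disfavour twisting about C3=C8, making this an atom-economic dimerization that releases nothing.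

**Compound list**
1 | methyl 2-methoxybenzoate | COC(=O)c1ccccc1OC | starting material
2 | potassium methoxy(2-methoxycyclohexa-2,5-dien-1-ylidene)methanolate (potassium dienolate) | COC([O-])=C1C=CCC=C1OC.[K+] | intermediate
3 | methyl 2-methoxycyclohexa-2,5-diene-1-carboxylate (racemic) | COC(=O)C1C=CCC=C1OC | intermediate
4 | methyl 6-oxocyclohex-2-ene-1-carboxylate (racemic; keto form of a keto/dienol pair) | COC(=O)C1C=CCCC1=O | intermediate
5 | sodium 2-(methoxycarbonyl)cyclohexa-1,3-dien-1-olate (sodium dienolate) | COC(=O)C1=C([O-])CCC=C1.[Na+] | intermediate
6 | methyl 2-{[(trifluoromethyl)sulfonyl]oxy}cyclohexa-1,5-diene-1-carboxylate | COC(=O)C1=C(OS(=O)(=O)C(F)(F)F)CCC=C1 | intermediate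
7 | pent-1-yne | CCCC#C | starting material
8 | methyl 2-(pent-1-yn-1-yl)cyclohexa-1,5-diene-1-carboxylate | CCCC#CC1=C(C(=O)OC)C=CCC1 | intermediate
9 | lithium 2-(pent-1-yn-1-yl)cyclohexa-1,5-diene-1-carboxylate | CCCC#CC1=C(C(=O)[O-])C=CCC1.[Li+] | intermediate
10 | 2-(pent-1-yn-1-yl)cyclohexa-1,5-diene-1-carboxylic acid | CCCC#CC1=C(C(=O)O)C=CCC1 | intermediate
11 | (Z)-ligustilide, (3Z)-3-butylidene-4,5-dihydro-2-benzofuran-1(3H)-one | CCC/C=C1\OC(=O)C2=C1CCC=C2 | intermediate
12 | (6S,7R,3a'R,7a'S)-6.7a',7.3a'-cyclodimer of (Z)-ligustilide: cyclobutane C6–C7–C3a'–C7a'; unprimed unit keeps its C3a=C7a butenolide, primed unit keeps C6'=C7' and its enol lactone; both butylidenes Z; H6 and H7 cis; ring A and the primed lactone on one face, the primed cyclohexene on the other | CCC/C=C1\OC(=O)C2=C1CC[C@H]1[C@@H]2[C@]23CCC=C[C@]12C(=O)O/C3=C\CCC | target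

**Step count**
Total step count: 7. Longest linear sequence: 7 steps (1 to 12; both halves of 12 come from the same intermediate 11).

**Steps most likely to fail**

Step 7 (proposed new method).
- What may go wrong: insufficient control by the protein, giving regio- and stereoisomeric [2+2] or [4+2] dimers or low enantioselectivity; triplet Z/E isomerization of the butylidene groups; secondary photoreaction of the product; covalent capture of the electrophilic substrate by nucleophilic residues; background racemic dimerization.
- Fallback (known chemistry), setting out from 11 and coming back at 12: sensitized [2+2] photodimerization of 11 without protein (thioxanthone, 405 nm, degassed concentrated MeCN solution, 0 °C). The racemic cross-dimer would be separated from its constitutional isomers by chromatography and resolved by preparative HPLC on an amylose tris(3,5-dimethylphenylcarbamate) phase. This should give 12 together with its mirror image, the (6R,7S,3a'S,7a'R)-cyclodimer of (Z)-ligustilide F1. The absolute configuration would be assigned by X-ray analysis or by comparing circular dichroism with calculation.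

Step 6.
- What may go wrong: 6-endo-dig closure to the isomeric 2-pyranone, or oxidative aromatization of the dihydro ring during cyclization.
- Fallback, setting out from triflate 6 and coming back at 11, building the butylidene by carbonyl chemistry instead of alkyne activation: Stille coupling of 6 with (tributylstannyl)methanol (Pd(PPh3)4, LiCl, dioxane, 90 °C) should give methyl 2-(hydroxymethyl)cyclohexa-1,5-diene-1-carboxylate F2. On warming with a trace of TsOH, F2 should lactonize to 4,5-dihydro-2-benzofuran-1(3H)-one F3. A one-flask vinylogous Mukaiyama aldol and elimination follows. TBSOTf and i-Pr2NEt in CH2Cl2 convert F3 into tert-butyl[(4,5-dihydro-2-benzofuran-1-yl)oxy]dimethylsilane F4. F4 adds to butanal at C3 to give 3-[1-(tert-butyldimethylsilyloxy)butyl]-4,5-dihydro-2-benzofuran-1(3H)-one F5. DBU then eliminates the silanol to the thermodynamically preferred Z-butylidene lactone 11.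

Step 5.
- What may go wrong: base-induced migration of the ring double bonds, aromatization, or sluggish hydrolysis of the hindered tetrasubstituted enoate.
- Fallback, setting out from 8 and coming back at 10 by a redox detour that avoids base: i-Bu2AlH (CH2Cl2, −78 °C) should reduce the ester to [2-(pent-1-yn-1-yl)cyclohexa-1,5-dien-1-yl]methanol F6. MnO2 (CH2Cl2, rt) should oxidize this allylic alcohol to 2-(pent-1-yn-1-yl)cyclohexa-1,5-diene-1-carbaldehyde F7. Pinnick oxidation (NaClO2, NaH2PO4, 2-methylbut-2-ene, t-BuOH/H2O) should then give acid 10.

**Further compounds**
F1 | step 7 | (6R,7S,3a'S,7a'R)-6.7a',7.3a'-cyclodimer of (Z)-ligustilide (enantiomer of 12) | CCC/C=C1\OC(=O)C2=C1CC[C@@H]1[C@H]2[C@@]23CCC=C[C@@]12C(=O)O/C3=C\CCC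
F2 | step 6 | methyl 2-(hydroxymethyl)cyclohexa-1,5-diene-1-carboxylate | COC(=O)C1=C(CO)CCC=C1
F3 | step 6 | 4,5-dihydro-2-benzofuran-1(3H)-one | O=C1OCC2=C1C=CCC2
F4 | step 6 | tert-butyl[(4,5-dihydro-2-benzofuran-1-yl)oxy]dimethylsilane | CC(C)(C)[Si](C)(C)Oc1occ2CCC=Cc12
F5 | step 6 | 3-[1-(tert-butyldimethylsilyloxy)butyl]-4,5-dihydro-2-benzofuran-1(3H)-one (racemic diastereomer mixture) | CCCC(O[Si](C)(C)C(C)(C)C)C1OC(=O)C2=C1CCC=C2
F6 | step 5 | [2-(pent-1-yn-1-yl)cyclohexa-1,5-dien-1-yl]methanol | CCCC#CC1=C(CO)C=CCC1
F7 | step 5 | 2-(pent-1-yn-1-yl)cyclohexa-1,5-diene-1-carbaldehyde | CCCC#CC1=C(C=O)C=CCC1
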